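Numbering follows benzofuran (O1, C2, C3, C3a, C4–C7, C7a). Ring A is the benzo ring, ring B the guaiacyl ring on C2, ring C the eugenol ring.
Cuts, in retrosynthetic order: O–Si on ring B; C5–allyl (back to C5–Cl); C3a–C7a and C4–C5 together (ring A back to a pyridazine plus an ethynyl group); O1–C(diazine); C2–C3; last, the carbonyl–alkyne bond and the O–CH2 bond of the ring C arm.
Enabling feature: ring A (C3a, C4, C5, C6, C7, C7a) is fused to the dihydrofuran along C3a–C7a, so O1–C2–C3 is a three-atom tether between a diazine carbon on O1 and an alkyne carbon on C3.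
Forward: rings B and C are bought. The chain grows ring C arm → C3 → C2/ring B → diazine on O1, then ring A and the dihydrofuran ring form in one thermal operation with loss of N2. The C5 allyl group and the free phenol come last.
Stereochemistry: one catalytic ketone reduction sets a propargylic carbinol. Its chirality passes centre → allene axis → C3 (net inversion) while anti addition to the aldehyde sets C2, and the anti pair becomes the trans (2S,3R) pair without being touched again.
Key step: step 9

Assumption: the palladium/indium allenylation is taken to follow its usual course (anti SN2' palladation, retention on transfer to indium, syn SE2' addition), that is net inversion at the mesylate carbon. Were the sense opposite, the (S,S) ligand would be used in step 3.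

Step 1
Reactants: 1 eugenol; 2 2-chloro-N-methoxy-N-methylacetamide
Product: 3 2-(4-allyl-2-methoxyphenoxy)-N-methoxy-N-methylacetamide
Conditions: K2CO3, NaI (cat.), MeCN, 70 °C
Reagents that add atoms: none
Why: Williamson ether synthesis in which the phenoxide of eugenol displaces the primary α-chloro amide (iodide-assisted SN2) under carbonate conditions too mild to move the allyl double bond into conjugation.

Step 2
Reactants: 3 2-(4-allyl-2-methoxyphenoxy)-N-methoxy-N-methylacetamide; 4 trimethylsilylacetylene
Product: 6 1-(4-allyl-2-methoxyphenoxy)-4-(trimethylsilyl)but-3-yn-2-one, via lithium (trimethylsilyl)acetylide 5 (not isolated)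
Conditions: 4, n-BuLi, THF, −78 °C; then 3, −78 to −20 °C; then cold 1 M HCl
Reagents that add atoms: none
Why: Weinreb ketone synthesis, in which the N-methoxy-N-methyl amide accepts only one equivalent of acetylide 5 and releases the ketone on the acidic quench, so over-addition is excluded.

Step 3
Reactants: 6 1-(4-allyl-2-methoxyphenoxy)-4-(trimethylsilyl)but-3-yn-2-one
Product: 7 (S)-1-(4-allyl-2-methoxyphenoxy)-4-(trimethylsilyl)but-3-yn-2-ol
Conditions: Ru[(R,R)-TsDPEN](p-cymene) (2 mol %), i-PrOH, rt
Reagents that add atoms: none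
Why: Noyori asymmetric transfer hydrogenation of an alkynyl ketone, in which hydride and proton are delivered to the carbonyl face that places the alkyne under the arene ligand; the (R,R) ligand gives the carbinol labelled S here because CH2OAr outranks the alkynyl group, and the isolated allyl double bond is inert.

Step 4
Reactants: 7 (S)-1-(4-allyl-2-methoxyphenoxy)-4-(trimethylsilyl)but-3-yn-2-ol
Product: 8 (S)-1-(4-allyl-2-methoxyphenoxy)but-3-yn-2-ol
Conditions: K2CO3 (0.2 equiv), MeOH, rt
Reagents that add atoms: none
Why: Base-catalysed protodesilylation of an alkynylsilane by methanol, which touches neither the carbinol stereocentre nor the aryl ether and is done here, before ring B with its aryl silyl ether is present.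

Step 5
Reactants: 8 (S)-1-(4-allyl-2-methoxyphenoxy)but-3-yn-2-ol
Product: 9 (S)-1-(4-allyl-2-methoxyphenoxy)but-3-yn-2-yl methanesulfonate
Conditions: MsCl, Et3N, CH2Cl2, −78 °C
Reagents that add atoms: methanesulfonyl chloride, CS(=O)(=O)Cl
Why: Standard O-sulfonylation of a secondary alcohol at low temperature, in which the C–O bond and hence the S configuration stay untouched; the mesylate is used without storage.

Step 6
Reactants: 10 vanillin
Product: 11 3-methoxy-4-(triisopropylsilyloxy)benzaldehyde
Conditions: i-Pr3SiCl, imidazole, DMF, rt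
Reagents that add atoms: chlorotriisopropylsilane, CC(C)[Si](Cl)(C(C)C)C(C)C
Why: Imidazole-promoted silylation of the phenol, chosen because a triisopropylsilyl aryl ether withstands alkoxide, 210 °C and aqueous phosphate and donates less into ring B than an alkyl ether would.

Step 7
Reactants: 9 (S)-1-(4-allyl-2-methoxyphenoxy)but-3-yn-2-yl methanesulfonate; 11 3-methoxy-4-(triisopropylsilyloxy)benzaldehyde
Product: 13 (1S,2R)-2-[(4-allyl-2-methoxyphenoxy)methyl]-1-[3-methoxy-4-(triisopropylsilyloxy)phenyl]but-3-yn-1-ol (anti isomer), via (P)-allenylindium iodide mesylate 12 (not isolated)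
Conditions: Pd(OAc)2 (5 mol %), PPh3 (5 mol %), InI (1.5 equiv), THF–HMPA 4:1, rt; aqueous work-up; chromatographic removal of the syn isomer
Reagents that add atoms: none
Why: Palladium-catalysed, indium-mediated umpolung of a propargylic mesylate (allenylmetal SE2' addition): zerovalent palladium displaces the mesylate anti (SN2'), monovalent indium takes over the allenyl group with retention to give 12, and 12 adds to the aldehyde through a closed six-membered transition state syn to indium, so C3 is set by net inversion of the carbinol centre of 9 and C2 by the anti arrangement that keeps the aryl group of 11 away from the CH2OAr substituent of the allene.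

Step 8
Reactants: 13 (1S,2R)-2-[(4-allyl-2-methoxyphenoxy)methyl]-1-[3-methoxy-4-(triisopropylsilyloxy)phenyl]but-3-yn-1-ol; 14 3,6-dichloro-4-methoxypyridazine
Product: 16 6-chloro-4-methoxy-3-{(1S,2R)-2-[(4-allyl-2-methoxyphenoxy)methyl]-1-[3-methoxy-4-(triisopropylsilyloxy)phenyl]but-3-ynyloxy}pyridazine, via sodium alkoxide 15 (not isolated)
Conditions: NaH (1.1 equiv), THF, 0 °C; then 14 (1.2 equiv), 0 °C to rt; chromatographic removal of the C6-substituted isomer
Reagents that add atoms: none
Why: Nucleophilic aromatic substitution by addition–elimination: in the bond-fixed diazine the methoxy group feeds electron density through C4=C5 into C6=N1 and so deactivates C6–Cl, whereas C3–Cl keeps its imidoyl chloride character, feels the inductive pull of the neighbouring oxygen and can be reached by a sodium alkoxide held between N2 and OMe, so substitution should favour C3, with the carbinol C–O bond of 13 and hence C2 untouched.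

Step 9
Reactants: 16 6-chloro-4-methoxy-3-{(1S,2R)-2-[(4-allyl-2-methoxyphenoxy)methyl]-1-[3-methoxy-4-(triisopropylsilyloxy)phenyl]but-3-ynyloxy}pyridazine
Product: 18 (2S,3R)-3-[(4-allyl-2-methoxyphenoxy)methyl]-5-chloro-7-methoxy-2-[3-methoxy-4-(triisopropylsilyloxy)phenyl]-2,3-dihydrobenzofuran (trans isomer), via bridged 2,3-diazabicyclo[2.2.2]octatriene adduct 17 (not isolated)
Conditions: 1,3,5-triisopropylbenzene (0.02 M), BHT (10 mol %), Ar, sealed tube, 210 °C
Reagents that add atoms: none
Why: The diazine of 16 is the electron-poor 4π partner and the tethered terminal alkyne the 2π partner of an intramolecular inverse-electron-demand Diels–Alder reaction: the alkyne carbon bound to C3 bonds to the oxygen-bearing diazine carbon (C3a–C7a) and the terminal carbon to the chlorine-bearing one (C4–C5), giving bridged adduct 17, which loses N2 by retro-(4+2) cleavage and is then aromatic. The closest known reaction type is the thermal conversion of 3-(alk-3-ynyloxy)pyridazines into 2,3-dihydrobenzofurans, applied here to a diazine that carries one more donor. Ring A closes by the cycloaddition/cycloreversion pair, and the dihydrofuran ring closes as the five-membered tether ring of the same event through the C3a–C7a bond. No lasting stereocentre is created (the bridgeheads of 17 vanish on aromatisation), and C2 and C3 lie outside the reacting π systems, so the anti relation of 16 becomes the trans relation of 18. Regiochemistry is fixed by the three-atom tether O1–C2–C3, chemoselectivity for the alkyne over the ring C allyl group by the short tether against a macrocyclic alternative, and the two tether substituents populate the folded rotamer. The chlorine keeps the diazine LUMO low enough to offset the methoxy group, the silyl ether damps ionisation of the benzylic C2–O1 bond, and neutral, degassed, dilute conditions with a radical inhibitor guard the allyl group.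

Step 10
Reactants: 18 (2S,3R)-3-[(4-allyl-2-methoxyphenoxy)methyl]-5-chloro-7-methoxy-2-[3-methoxy-4-(triisopropylsilyloxy)phenyl]-2,3-dihydrobenzofuran; 19 allylboronic acid pinacol ester
Product: 20 (2S,3R)-5-allyl-3-[(4-allyl-2-methoxyphenoxy)methyl]-7-methoxy-2-[3-methoxy-4-(triisopropylsilyloxy)phenyl]-2,3-dihydrobenzofuran
Conditions: 19 (2 equiv), Pd(OAc)2 (5 mol %), SPhos (10 mol %), K3PO4 (3 equiv), degassed THF–H2O 10:1, 65 °C
Reagents that add atoms: none
Why: Suzuki–Miyaura coupling of an aryl chloride, in which the bulky electron-rich biaryl phosphine lets zerovalent palladium insert into the C5–Cl bond that O1 deactivates, the unsubstituted allyl boronate has no α/γ ambiguity, and the fluoride-free phosphate base leaves the silyl ether, both stereocentres and the position of the allyl double bonds alone.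

Step 11
Reactants: 20 (2S,3R)-5-allyl-3-[(4-allyl-2-methoxyphenoxy)methyl]-7-methoxy-2-[3-methoxy-4-(triisopropylsilyloxy)phenyl]-2,3-dihydrobenzofuran
Product: 21 4-{(2S,3R)-5-allyl-3-[(4-allyl-2-methoxyphenoxy)methyl]-7-methoxy-2,3-dihydrobenzofuran-2-yl}-2-methoxyphenol (target)
Conditions: Bu4NF (1.1 equiv), AcOH (1.1 equiv), THF, 0 °C
Reagents that add atoms: none
Why: Fluoride-induced cleavage of an aryl silyl ether, buffered with acetic acid so that no free phenoxide para to C2 can open the dihydrofuran through a quinone methide, which keeps C2 and C3 intact.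

Compound list
1 | eugenol (4-allyl-2-methoxyphenol) | C=CCc1ccc(O)c(OC)c1 | starting material
2 | 2-chloro-N-methoxy-N-methylacetamide | CON(C)C(=O)CCl | starting material
3 | 2-(4-allyl-2-methoxyphenoxy)-N-methoxy-N-methylacetamide | C=CCc1ccc(OCC(=O)N(C)OC)c(OC)c1 | intermediate
4 | trimethylsilylacetylene | C#C[Si](C)(C)C | starting material
5 | lithium (trimethylsilyl)acetylide (not isolated) | [Li+].[C-]#C[Si](C)(C)C | intermediate
6 | 1-(4-allyl-2-methoxyphenoxy)-4-(trimethylsilyl)but-3-yn-2-one | C=CCc1ccc(OCC(=O)C#C[Si](C)(C)C)c(OC)c1 | intermediate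
7 | (S)-1-(4-allyl-2-methoxyphenoxy)-4-(trimethylsilyl)but-3-yn-2-ol | C=CCc1ccc(OC[C@@H](O)C#C[Si](C)(C)C)c(OC)c1 | intermediate
8 | (S)-1-(4-allyl-2-methoxyphenoxy)but-3-yn-2-ol | C=CCc1ccc(OC[C@@H](O)C#C)c(OC)c1 | intermediate
9 | (S)-1-(4-allyl-2-methoxyphenoxy)but-3-yn-2-yl methanesulfonate | C=CCc1ccc(OC[C@@H](OS(C)(=O)=O)C#C)c(OC)c1 | intermediate
10 | vanillin (4-hydroxy-3-methoxybenzaldehyde) | COc1cc(C=O)ccc1O | starting material
11 | 3-methoxy-4-(triisopropylsilyloxy)benzaldehyde | COc1cc(C=O)ccc1O[Si](C(C)C)(C(C)C)C(C)C | intermediate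
12 | (P)-[4-(4-allyl-2-methoxyphenoxy)buta-1,2-dienyl]indium iodide methanesulfonate (not isolated) | [H]C([In](I)OS(C)(=O)=O)=[C@]=C([H])COc1ccc(CC=C)cc1OC | intermediate
13 | (1S,2R)-2-[(4-allyl-2-methoxyphenoxy)methyl]-1-[3-methoxy-4-(triisopropylsilyloxy)phenyl]but-3-yn-1-ol (anti) | C=CCc1ccc(OC[C@H]([C@H](O)c2ccc(O[Si](C(C)C)(C(C)C)C(C)C)c(OC)c2)C#C)c(OC)c1 | intermediate
14 | 3,6-dichloro-4-methoxypyridazine | COc1cc(Cl)nnc1Cl | starting material
15 | sodium alkoxide of 13 (not isolated) | C=CCc1ccc(OC[C@H]([C@H]([O-])c2ccc(O[Si](C(C)C)(C(C)C)C(C)C)c(OC)c2)C#C)c(OC)c1.[Na+] | intermediate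
16 | 6-chloro-4-methoxy-3-{(1S,2R)-2-[(4-allyl-2-methoxyphenoxy)methyl]-1-[3-methoxy-4-(triisopropylsilyloxy)phenyl]but-3-ynyloxy}pyridazine (key-step precursor) | C=CCc1ccc(OC[C@H]([C@H](Oc2nnc(Cl)cc2OC)c2ccc(O[Si](C(C)C)(C(C)C)C(C)C)c(OC)c2)C#C)c(OC)c1 | intermediate
17 | bridged 2,3-diazabicyclo[2.2.2]octatriene adduct of 16, bridgeheads C7a (O-substituted) and C5 (Cl-substituted), bridgehead configuration not defined (not isolated) | C=CCc1ccc(OC[C@H]2C3=CC4(Cl)C=C(OC)C3(N=N4)O[C@@H]2c2ccc(O[Si](C(C)C)(C(C)C)C(C)C)c(OC)c2)c(OC)c1 | intermediate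
18 | (2S,3R)-3-[(4-allyl-2-methoxyphenoxy)methyl]-5-chloro-7-methoxy-2-[3-methoxy-4-(triisopropylsilyloxy)phenyl]-2,3-dihydrobenzofuran (trans; key-step product) | C=CCc1ccc(OC[C@H]2c3cc(Cl)cc(OC)c3O[C@@H]2c2ccc(O[Si](C(C)C)(C(C)C)C(C)C)c(OC)c2)c(OC)c1 | intermediate
19 | allylboronic acid pinacol ester | C=CCB1OC(C)(C)C(C)(C)O1 | starting material
20 | (2S,3R)-5-allyl-3-[(4-allyl-2-methoxyphenoxy)methyl]-7-methoxy-2-[3-methoxy-4-(triisopropylsilyloxy)phenyl]-2,3-dihydrobenzofuran | C=CCc1ccc(OC[C@H]2c3cc(CC=C)cc(OC)c3O[C@@H]2c2ccc(O[Si](C(C)C)(C(C)C)C(C)C)c(OC)c2)c(OC)c1 | intermediate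
21 | 4-{(2S,3R)-5-allyl-3-[(4-allyl-2-methoxyphenoxy)methyl]-7-methoxy-2,3-dihydrobenzofuran-2-yl}-2-methoxyphenol | C=CCc1ccc(OC[C@H]2c3cc(CC=C)cc(OC)c3O[C@@H]2c2ccc(O)c(OC)c2)c(OC)c1 | target

Total step count: 11. Longest linear sequence: 10 steps (steps 1–5 and 7–11, from eugenol).

Steps most likely to fail

Step 9 (key step). The cycloaddition of the doubly alkoxy-substituted diazine may be slower than thermal cleavage of the benzylic C2–O1 bond (retro-ene loss of the diazinone, or ionisation followed by an O-to-N shift). The fallback keeps the same ring closure but changes the activating group. It sets out from 16 and comes back at 20.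
- The chlorine of 16 is exchanged for an ester by palladium-catalysed methoxycarbonylation (Pd(OAc)2, dppf, CO, Et3N, MeOH–DMF, 70 °C). Methanolysis of the acylpalladium species should outrun any capture by the remote alkyne. This gives pyridazine ester F1.
- With the stronger acceptor on the carbon that becomes C5, the same cycloaddition should need markedly less heat. It should run through bridged adduct F2 to benzofuran ester F3.
- Reduction with i-Bu2AlH (CH2Cl2, −78 °C) gives benzylic alcohol F4, and PPh3/N-chlorosuccinimide gives benzylic chloride F5.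
- Migita–Kosugi–Stille coupling of F5 with tributyl(vinyl)stannane (Pd(PPh3)4, THF, 65 °C) builds the CH2–CH=CH2 group and delivers 20.

Step 7. Three processes may erode the step: expulsion of the aryloxide from the propargylmetal tautomer of the allenyl species, racemisation at the allenylpalladium stage, and poor anti/syn discrimination with an aromatic aldehyde. The fallback replaces the transient polar allenylmetal by an isolable allenylboron reagent. It sets out from 7 and comes back at 13.
- Alcohol 7 is converted (ClCO2Me, pyridine, CH2Cl2, 0 °C) into propargylic carbonate F6.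
- Copper-catalysed anti SN2' borylation (Cu(O-t-Bu), Xantphos, B2pin2, THF, rt) gives the axially chiral allenylboronate F7, whose covalent C–B bond has no tendency to expel aryloxide.
- Heating F7 with 11 in toluene lets the allenylboration run through a closed six-membered transition state to boric ester F8. Hydrolytic work-up frees silylalkynyl alcohol F9, in the same anti (1S,2R) sense as in step 7.
- Short exposure to K2CO3 in MeOH at 0 °C removes only the alkynyl silyl group and gives 13.

Step 8. The hindered secondary alkoxide may attack C6 instead of the more crowded C3, so that most of the material ends up as the wrong regioisomer. The fallback uses an electrophile whose reactive position is defined by its leaving group. It sets out from 13 (as alkoxide 15) and comes back at 16.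
- Purchased aminopyridazine F10 (6-chloro-4-methoxypyridazin-3-amine) already has the position next to the methoxy group marked. It is diazotised in HF–pyridine (NaNO2, −10 °C to rt).
- Diazonium fluoride F11 loses N2 (Balz–Schiemann-type fluorodediazoniation) to give fluoropyridazine F12.
- Fluoride leaves far faster than chloride in addition–elimination, so 15 should enter F12 only at C3 (THF, −20 °C) and give 16 as a single regioisomer.

Further compounds
F1 | step 9 | methyl 6-{(1S,2R)-2-[(4-allyl-2-methoxyphenoxy)methyl]-1-[3-methoxy-4-(triisopropylsilyloxy)phenyl]but-3-ynyloxy}-5-methoxypyridazine-3-carboxylate | C=CCc1ccc(OC[C@H]([C@H](Oc2nnc(C(=O)OC)cc2OC)c2ccc(O[Si](C(C)C)(C(C)C)C(C)C)c(OC)c2)C#C)c(OC)c1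
F2 | step 9 | bridged 2,3-diazabicyclo[2.2.2]octatriene adduct of F1 (bridgehead configuration not defined) | C=CCc1ccc(OC[C@H]2C3=CC4(C(=O)OC)C=C(OC)C3(N=N4)O[C@@H]2c2ccc(O[Si](C(C)C)(C(C)C)C(C)C)c(OC)c2)c(OC)c1
F3 | step 9 | methyl (2S,3R)-3-[(4-allyl-2-methoxyphenoxy)methyl]-7-methoxy-2-[3-methoxy-4-(triisopropylsilyloxy)phenyl]-2,3-dihydrobenzofuran-5-carboxylate | C=CCc1ccc(OC[C@H]2c3cc(C(=O)OC)cc(OC)c3O[C@@H]2c2ccc(O[Si](C(C)C)(C(C)C)C(C)C)c(OC)c2)c(OC)c1
F4 | step 9 | {(2S,3R)-3-[(4-allyl-2-methoxyphenoxy)methyl]-7-methoxy-2-[3-methoxy-4-(triisopropylsilyloxy)phenyl]-2,3-dihydrobenzofuran-5-yl}methanol | C=CCc1ccc(OC[C@H]2c3cc(CO)cc(OC)c3O[C@@H]2c2ccc(O[Si](C(C)C)(C(C)C)C(C)C)c(OC)c2)c(OC)c1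
F5 | step 9 | (2S,3R)-3-[(4-allyl-2-methoxyphenoxy)methyl]-5-(chloromethyl)-7-methoxy-2-[3-methoxy-4-(triisopropylsilyloxy)phenyl]-2,3-dihydrobenzofuran | C=CCc1ccc(OC[C@H]2c3cc(CCl)cc(OC)c3O[C@@H]2c2ccc(O[Si](C(C)C)(C(C)C)C(C)C)c(OC)c2)c(OC)c1
F6 | step 7 | (S)-1-(4-allyl-2-methoxyphenoxy)-4-(trimethylsilyl)but-3-yn-2-yl methyl carbonate | C=CCc1ccc(OC[C@@H](OC(=O)OC)C#C[Si](C)(C)C)c(OC)c1
F7 | step 7 | (M)-2-[4-(4-allyl-2-methoxyphenoxy)-1-(trimethylsilyl)buta-1,2-dienyl]-4,4,5,5-tetramethyl-1,3,2-dioxaborolane | C[Si](C)(C)C(B1OC(C)(C)C(C)(C)O1)=[C@]=C([H])COc1ccc(CC=C)cc1OC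
F8 | step 7 | O-(pinacolatoboryl) derivative of F9 | C=CCc1ccc(OC[C@H]([C@H](OB2OC(C)(C)C(C)(C)O2)c2ccc(O[Si](C(C)C)(C(C)C)C(C)C)c(OC)c2)C#C[Si](C)(C)C)c(OC)c1
F9 | step 7 | (1S,2R)-2-[(4-allyl-2-methoxyphenoxy)methyl]-1-[3-methoxy-4-(triisopropylsilyloxy)phenyl]-4-(trimethylsilyl)but-3-yn-1-ol | C=CCc1ccc(OC[C@H]([C@H](O)c2ccc(O[Si](C(C)C)(C(C)C)C(C)C)c(OC)c2)C#C[Si](C)(C)C)c(OC)c1
F10 | step 8 | 6-chloro-4-methoxypyridazin-3-amine (purchased) | COc1cc(Cl)nnc1N
F11 | step 8 | 6-chloro-4-methoxypyridazine-3-diazonium fluoride | COc1cc(Cl)nnc1[N+]#N.[F-]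
F12 | step 8 | 6-chloro-3-fluoro-4-methoxypyridazine | COc1cc(Cl)nnc1F
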